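**Strategy.** The ten-membered carbocycle is closed late at the C3–C4 bond, the sp3–sp2 bond between the C3 methylene and the methyl-bearing carbon of the (4Z)-olefin, by an intramolecular B-alkyl Suzuki–Miyaura coupling. The step exploits the ring-cis,cis 1,5-diene C10=C1–C2–C3–C4=C5 hidden in the target (the C1–C10 epoxide is a masked ring-cis olefin). Anti-Markovnikov hydroboration of a terminal C2=C3 vinyl group gives the C3 borane, which couples with retention to a (Z)-C4 vinyl iodide. The precursor is an acyclic iodo-triene diacetate; its C10=C1 geometry is set beforehand in a temporary dihydropyranone ring (ring-closing metathesis), later opened by Wittig methylenation of the lactol.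

Key step: step 15

Remark: germacrane numbering is used throughout (ring carbons C1–C10; C1–C10 epoxide, C4=C5 olefin, acetoxy groups on C6 and C8, isopropyl on C7, C14 = formyl carbon on C10, C15 = methyl on C4). The CIP descriptors of C6, C7 and C10 change along the route with the substituents, although the spatial arrangement stays the same.

**Step 1**
Reactants: 1 but-2-yn-1-ol
Product: 3 (Z)-3-iodobut-2-en-1-ol, via cyclic alkenylaluminate 2 (not isolated)
Conditions: NaAlH2(OCH2CH2OCH3)2, Et2O, 0 °C to rt; EtOAc; then I2, THF, −78 to 0 °C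
Reagents that add atoms: iodine, II
Why: Alkoxide-directed trans-hydroalumination of the propargylic alcohol places aluminium on the distal carbon in a five-membered aluminate, and iodinolysis with retention gives the (Z)-iodide that later becomes the ring-cis C4=C5 olefin (hydroalumination–iodination).

**Step 2**
Reactants: 3 (Z)-3-iodobut-2-en-1-ol
Product: 4 (Z)-3-iodobut-2-enal
Conditions: activated MnO2, CH2Cl2, rt, dark
Reagents that add atoms: none
Why: MnO2 oxidises the allylic alcohol to the enal under neutral conditions that should not isomerise the (Z)-iodoalkene (allylic oxidation).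

**Step 3**
Reactants: 5 (R)-4-benzyl-1,3-oxazolidin-2-one; 6 3-methylbutanoyl chloride
Product: 7 (R)-4-benzyl-3-(3-methylbutanoyl)-1,3-oxazolidin-2-one
Conditions: n-BuLi, THF, −78 °C; then 6, −78 to 0 °C
Reagents that add atoms: none
Why: N-Acylation of the lithiated oxazolidinone with the acid chloride is a standard imide formation and touches no stereocentre.

**Step 4**
Reactants: 7 (R)-4-benzyl-3-(3-methylbutanoyl)-1,3-oxazolidin-2-one; 4 (Z)-3-iodobut-2-enal
Product: 9 (4R)-4-benzyl-3-[(2R,3R,4Z)-3-hydroxy-5-iodo-2-(propan-2-yl)hex-4-enoyl]-1,3-oxazolidin-2-one, via dibutylboron enolate 8 (not isolated)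
Conditions: n-Bu2BOTf, i-Pr2NEt, CH2Cl2, −78 to 0 °C; 4, −78 to 0 °C; pH 7 buffer, MeOH, H2O2, 0 °C
Reagents that add atoms: none
Why: Evans syn aldol: the (Z)-boron enolate reacts through a Zimmerman–Traxler chair with the aldehyde on the face opposite the benzyl group of the (R)-auxiliary, which sets C7 and C6 syn in the required sense (2R,3R in 9, corresponding to 7S,6S of the target).

**Step 5**
Reactants: 9 aldol adduct
Product: 10 (2R,3R,4Z)-3-hydroxy-5-iodo-N-methoxy-N-methyl-2-(propan-2-yl)hex-4-enamide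
Conditions: MeNHOMe·HCl, AlMe3, CH2Cl2, −20 to 0 °C; aq. KNaC4H4O6 work-up
Reagents that add atoms: N,O-dimethylhydroxylamine hydrochloride, CNOC.Cl
Why: Aluminium amide transamination of the β-hydroxy imide (Weinreb amide formation) is assisted by the free hydroxyl and frees the auxiliary without epimerising C7.

**Step 6**
Reactants: 11 2-methylidenepropane-1,3-diol
Product: 12 2-{[(tert-butyldimethylsilyl)oxy]methyl}prop-2-en-1-ol
Conditions: NaH (1 equiv), THF, 0 °C to rt; TBSCl (1 equiv)
Reagents that add atoms: tert-butyldimethylsilyl chloride, CC(C)(C)[Si](C)(C)Cl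
Why: Monodeprotonation of the symmetrical diol and silylation of the mono-alkoxide should give mainly the monosilyl ether (monoprotection of a symmetrical diol; no stereocentre).

**Step 7**
Reactants: 12 monosilyl ether
Product: 13 tert-butyl{[2-(chloromethyl)prop-2-en-1-yl]oxy}dimethylsilane
Conditions: N-chlorosuccinimide, Me2S, CH2Cl2, −20 to 0 °C
Reagents that add atoms: N-chlorosuccinimide, O=C1CCC(=O)N1Cl
Why: Corey–Kim-type chlorination through the alkoxysulfonium salt converts the primary allylic alcohol into the chloride under neutral conditions that spare the silyl ether.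

**Step 8**
Reactants: 13 allylic chloride; 10 Weinreb amide
Product: 15 (5R,6R,7Z)-1-[(tert-butyldimethylsilyl)oxy]-6-hydroxy-8-iodo-2-methylidene-5-(propan-2-yl)non-7-en-4-one, via allylmagnesium chloride 14 (not isolated)
Conditions: Mg, THF, 0 °C (13 added slowly; 3.5 equiv of 14); then 10, THF, −78 to −20 °C; aq. NH4Cl at −20 °C
Reagents that add atoms: none
Why: The allylic Grignard reagent first deprotonates the hydroxyl and then adds once to the Weinreb amide, because the chelated tetrahedral intermediate survives until the cold quench, giving the β-hydroxy ketone with C6 and C7 untouched (Weinreb ketone synthesis).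

**Step 9**
Reactants: 15 β-hydroxy ketone
Product: 17 (4R,5S,6R,7Z)-1-[(tert-butyldimethylsilyl)oxy]-8-iodo-2-methylidene-5-(propan-2-yl)non-7-ene-4,6-diol, via diethylboryl aldolate 16 (not isolated)
Conditions: Et2BOMe, THF/MeOH 4:1, −78 °C; NaBH4, −78 °C; AcOH; repeated evaporation from MeOH
Reagents that add atoms: none
Why: Narasaka–Prasad reduction: the boron chelate adopts a half-chair with the C6 alkenyl group equatorial and external hydride adds axially, setting C8 (R) 1,3-syn to C6 and completing the all-syn C6–C7–C8 triad.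

**Step 10**
Reactants: 17 syn-diol
Product: 18 (4R,5S,6R,7Z)-1-[(tert-butyldimethylsilyl)oxy]-8-iodo-2-methylidene-5-(propan-2-yl)non-7-ene-4,6-diyl di(prop-2-enoate)
Conditions: acryloyl chloride, i-Pr2NEt, CH2Cl2, −20 to 0 °C
Reagents that add atoms: acryloyl chloride, C=CC(=O)Cl
Why: Double O-acylation puts the metathesis partner on O8 and at the same time masks O6 as an ester that the later hydride step removes.

**Step 11**
Reactants: 18 bis-acrylate
Product: 19 (2Z,4R,5S)-5-[(2R)-4-{[(tert-butyldimethylsilyl)oxy]methyl}-6-oxo-3,6-dihydro-2H-pyran-2-yl]-2-iodo-6-methylhept-2-en-4-yl prop-2-enoate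
Conditions: second-generation Grubbs catalyst (H2IMes)(PCy3)Cl2Ru=CHPh (10 mol %), CH2Cl2 (2 mM), reflux
Reagents that add atoms: none
Why: Ring-closing metathesis between the O8 acrylate and the 1,1-disubstituted C10 olefin closes a six-membered 5,6-dihydropyran-2-one whose ring forces C9 and C2 cis on the new trisubstituted C1=C10 double bond, whereas the O6 acrylate could only give an eight-membered ring and should stay.

**Step 12**
Reactants: 19 unsaturated lactone
Product: 20 (2Z,4R,5R)-5-[(2R)-4-{[(tert-butyldimethylsilyl)oxy]methyl}-6-hydroxy-3,6-dihydro-2H-pyran-2-yl]-2-iodo-6-methylhept-2-en-4-ol (lactol, both anomers)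
Conditions: i-Bu2AlH (2.6 equiv), CH2Cl2, −78 °C; MeOH, aq. KNaC4H4O6
Reagents that add atoms: none
Why: At −78 °C i-Bu2AlH stops at the tetrahedral aluminate of both esters, so the unsaturated lactone gives the lactol and the O6 acrylate is cleaved to the free alcohol on work-up (partial reduction of a lactone to a lactol).

**Step 13**
Reactants: 20 lactol
Product: 21 (3E,6R,7S,8R,9Z)-4-{[(tert-butyldimethylsilyl)oxy]methyl}-10-iodo-7-(propan-2-yl)undeca-1,3,9-triene-6,8-diol
Conditions: Ph3PCH3Br, KN(SiMe3)2, THF, 0 °C; then 20, 0 °C to rt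
Reagents that add atoms: methyltriphenylphosphonium bromide, C[P+](c1ccccc1)(c1ccccc1)c1ccccc1.[Br-]
Why: Wittig methylenation of the lactol through its open (Z)-hydroxy-enal form adds C3 and releases O8, and the ring-derived C1=C10 geometry should be retained because the aldehyde is trapped faster than it can isomerise.

**Step 14**
Reactants: 21 triene diol
Product: 22 (3E,6R,7S,8R,9Z)-4-{[(tert-butyldimethylsilyl)oxy]methyl}-10-iodo-7-(propan-2-yl)undeca-1,3,9-triene-6,8-diyl diacetate
Conditions: Ac2O, pyridine, DMAP (cat.), CH2Cl2, rt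
Reagents that add atoms: acetic anhydride, CC(=O)OC(C)=O
Why: DMAP-catalysed acetylation of both secondary alcohols installs the two acetates of the target without touching a stereocentre.

**Step 15**
Reactants: 22 iodo-triene diacetate
Product: 24 (1S,2Z,6E,9R,10S)-7-{[(tert-butyldimethylsilyl)oxy]methyl}-3-methyl-10-(propan-2-yl)cyclodeca-2,6-diene-1,9-diyl diacetate, via alkylborane 23 (not isolated)
Conditions: 9-BBN-H (dimer), THF, 0 °C to rt; then aq. Cs2CO3 and slow addition to PdCl2(dppf) (15 mol %), AsPh3, DMF/THF/H2O, rt to 40 °C, final about 1 mM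
Reagents that add atoms: none
Why: 9-BBN-H adds anti-Markovnikov to the monosubstituted C2=C3 terminus of the diene, the trisubstituted C1=C10 and iodo-substituted C4=C5 olefins being too hindered, so boron sits on C3; oxidative addition of the C4–I bond to zerovalent palladium, transmetalation of the hydroxyborate and reductive elimination then forge C3–C4, the closest known reaction type being the intramolecular B-alkyl Suzuki–Miyaura macrocyclisation of ω-boryl alkenyl iodides. The ten-membered carbocycle is closed by reductive elimination from an eleven-membered alkyl(alkenyl)palladacycle, a direct macrocyclisation with no second ring involved. No stereocentre is formed; the ring-cis (Z) geometry of C4=C5 is controlled by the geometry of the iodide, since oxidative addition and reductive elimination at sp2 carbon go with retention, and C6, C7 and C8 are not touched. The step needs cyclisation to outrun oligomerisation and β-hydride elimination of the alkylpalladium: slow addition to about 1 mM, the two ring-cis olefins and the branched all-syn C6–C8 segment that pre-fold the chain, and the wide-bite-angle dppf ligand with AsPh3 should secure this. The carbonate base near room temperature should leave both acetates and the silyl ether intact.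

**Step 16**
Reactants: 24 silyl ether macrocycle
Product: 25 (1S,2Z,6E,9R,10S)-7-(hydroxymethyl)-3-methyl-10-(propan-2-yl)cyclodeca-2,6-diene-1,9-diyl diacetate
Conditions: HF·pyridine, pyridine, THF, 0 °C
Reagents that add atoms: none
Why: Buffered HF·pyridine cleaves the primary allylic silyl ether while the acetates and both olefins stay inert (fluoride desilylation).

**Step 17**
Reactants: 25 allylic alcohol
Product: 26 (1R,4Z,6S,7S,8R,10R)-1,10-epoxy-14-hydroxygermacr-4-ene-6,8-diyl diacetate
Conditions: Ti(OiPr)4, diethyl D-(−)-tartrate, t-BuOOH (anhydrous), 4 Å molecular sieves, CH2Cl2, −20 °C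
Reagents that add atoms: tert-butyl hydroperoxide, CC(C)(C)OO
Why: Sharpless asymmetric epoxidation: the titanium tartrate complex binds the C14 hydroxyl and delivers oxygen only to the C1=C10 allylic-alcohol olefin, the D-tartrate directing it to the face that gives the C1 (R) and C10 configuration of the target (reagent control), while the C4=C5 olefin of the allylic acetate is not a substrate.

**Step 18**
Reactants: 26 epoxy alcohol
Product: 27 (1R,4Z,6S,7S,8R,10S)-6,8-diacetoxy-1,10-epoxygermacr-4-en-14-al (target)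
Conditions: Dess–Martin periodinane, NaHCO3, CH2Cl2, 0 °C to rt
Reagents that add atoms: none
Why: Dess–Martin oxidation under bicarbonate buffer converts the primary epoxy alcohol into the epoxy aldehyde without opening the epoxide, and the quaternary C10 cannot epimerise.

**Compound list**

1 | but-2-yn-1-ol | CC#CCO | starting material
2 | sodium 2,2-bis(2-methoxyethoxy)-3-methyl-2,5-dihydro-1,2-oxaluminol-2-uide (cyclic alkenylaluminate) | CC1=CCO[Al-]1(OCCOC)OCCOC.[Na+] | intermediate
3 | (Z)-3-iodobut-2-en-1-ol | C/C(I)=C/CO | intermediate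
4 | (Z)-3-iodobut-2-enal | C/C(I)=C/C=O | intermediate
5 | (R)-4-benzyl-1,3-oxazolidin-2-one | O=C1N[C@H](Cc2ccccc2)CO1 | starting material
6 | 3-methylbutanoyl chloride | CC(C)CC(=O)Cl | starting material
7 | (R)-4-benzyl-3-(3-methylbutanoyl)-1,3-oxazolidin-2-one | CC(C)CC(=O)N1[C@H](Cc2ccccc2)COC1=O | intermediate
8 | (Z)-dibutylboron enolate of 7 | CC(C)/C=C(\OB(CCCC)CCCC)N1[C@H](Cc2ccccc2)COC1=O | intermediate
9 | (4R)-4-benzyl-3-[(2R,3R,4Z)-3-hydroxy-5-iodo-2-(propan-2-yl)hex-4-enoyl]-1,3-oxazolidin-2-one | O[C@H]([C@@H](C(C)C)C(=O)N1[C@H](Cc2ccccc2)COC1=O)/C=C(/C)I | intermediate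
10 | (2R,3R,4Z)-3-hydroxy-5-iodo-N-methoxy-N-methyl-2-(propan-2-yl)hex-4-enamide | O[C@H]([C@@H](C(C)C)C(=O)N(C)OC)/C=C(/C)I | intermediate
11 | 2-methylidenepropane-1,3-diol | C=C(CO)CO | starting material
12 | 2-{[(tert-butyldimethylsilyl)oxy]methyl}prop-2-en-1-ol | C=C(CO)CO[Si](C)(C)C(C)(C)C | intermediate
13 | tert-butyl{[2-(chloromethyl)prop-2-en-1-yl]oxy}dimethylsilane | C=C(CCl)CO[Si](C)(C)C(C)(C)C | intermediate
14 | (2-{[(tert-butyldimethylsilyl)oxy]methyl}prop-2-en-1-yl)magnesium chloride | C=C(C[Mg]Cl)CO[Si](C)(C)C(C)(C)C | intermediate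
15 | (5R,6R,7Z)-1-[(tert-butyldimethylsilyl)oxy]-6-hydroxy-8-iodo-2-methylidene-5-(propan-2-yl)non-7-en-4-one | O[C@H]([C@@H](C(C)C)C(=O)CC(=C)CO[Si](C)(C)C(C)(C)C)/C=C(/C)I | intermediate
16 | 6-O-diethylboryl derivative of 15 | CCB(CC)O[C@H]([C@@H](C(C)C)C(=O)CC(=C)CO[Si](C)(C)C(C)(C)C)/C=C(/C)I | intermediate
17 | (4R,5S,6R,7Z)-1-[(tert-butyldimethylsilyl)oxy]-8-iodo-2-methylidene-5-(propan-2-yl)non-7-ene-4,6-diol | O[C@H]([C@@H](C(C)C)[C@H](O)CC(=C)CO[Si](C)(C)C(C)(C)C)/C=C(/C)I | intermediate
18 | (4R,5S,6R,7Z)-1-[(tert-butyldimethylsilyl)oxy]-8-iodo-2-methylidene-5-(propan-2-yl)non-7-ene-4,6-diyl di(prop-2-enoate) | C=CC(=O)O[C@H]([C@@H](C(C)C)[C@H](OC(=O)C=C)CC(=C)CO[Si](C)(C)C(C)(C)C)/C=C(/C)I | intermediate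
19 | (2Z,4R,5S)-5-[(2R)-4-{[(tert-butyldimethylsilyl)oxy]methyl}-6-oxo-3,6-dihydro-2H-pyran-2-yl]-2-iodo-6-methylhept-2-en-4-yl prop-2-enoate | C=CC(=O)O[C@H]([C@@H](C(C)C)[C@H]1CC(CO[Si](C)(C)C(C)(C)C)=CC(=O)O1)/C=C(/C)I | intermediate
20 | (2Z,4R,5R)-5-[(2R)-4-{[(tert-butyldimethylsilyl)oxy]methyl}-6-hydroxy-3,6-dihydro-2H-pyran-2-yl]-2-iodo-6-methylhept-2-en-4-ol | O[C@H]([C@@H](C(C)C)[C@H]1CC(CO[Si](C)(C)C(C)(C)C)=CC(O)O1)/C=C(/C)I | intermediate
21 | (3E,6R,7S,8R,9Z)-4-{[(tert-butyldimethylsilyl)oxy]methyl}-10-iodo-7-(propan-2-yl)undeca-1,3,9-triene-6,8-diol | O[C@H]([C@@H](C(C)C)[C@H](O)C/C(CO[Si](C)(C)C(C)(C)C)=C\C=C)/C=C(/C)I | intermediate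
22 | (3E,6R,7S,8R,9Z)-4-{[(tert-butyldimethylsilyl)oxy]methyl}-10-iodo-7-(propan-2-yl)undeca-1,3,9-triene-6,8-diyl diacetate | CC(=O)O[C@H]([C@@H](C(C)C)[C@H](OC(C)=O)C/C(CO[Si](C)(C)C(C)(C)C)=C\C=C)/C=C(/C)I | intermediate
23 | (3E,6R,7S,8R,9Z)-1-(9-borabicyclo[3.3.1]nonan-9-yl)-4-{[(tert-butyldimethylsilyl)oxy]methyl}-10-iodo-7-(propan-2-yl)undeca-3,9-diene-6,8-diyl diacetate | CC(=O)O[C@H]([C@@H](C(C)C)[C@H](OC(C)=O)C/C(CO[Si](C)(C)C(C)(C)C)=C\CCB1C2CCCC1CCC2)/C=C(/C)I | intermediate
24 | (1S,2Z,6E,9R,10S)-7-{[(tert-butyldimethylsilyl)oxy]methyl}-3-methyl-10-(propan-2-yl)cyclodeca-2,6-diene-1,9-diyl diacetate | CC(=O)O[C@H]1/C=C(/C)CC/C=C(/CO[Si](C)(C)C(C)(C)C)C[C@@H](OC(C)=O)[C@@H]1C(C)C | intermediate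
25 | (1S,2Z,6E,9R,10S)-7-(hydroxymethyl)-3-methyl-10-(propan-2-yl)cyclodeca-2,6-diene-1,9-diyl diacetate | CC(=O)O[C@H]1/C=C(/C)CC/C=C(/CO)C[C@@H](OC(C)=O)[C@@H]1C(C)C | intermediate
26 | (1R,4Z,6S,7S,8R,10R)-1,10-epoxy-14-hydroxygermacr-4-ene-6,8-diyl diacetate | CC(=O)O[C@H]1/C=C(/C)CC[C@H]2O[C@@]2(CO)C[C@@H](OC(C)=O)[C@@H]1C(C)C | intermediate
27 | (1R,4Z,6S,7S,8R,10S)-6,8-diacetoxy-1,10-epoxygermacr-4-en-14-al | CC(=O)O[C@H]1/C=C(/C)CC[C@H]2O[C@@]2(C=O)C[C@@H](OC(C)=O)[C@@H]1C(C)C | target

**Step count.** Total: 18 steps. Longest linear sequence: 15 steps (1, 2, 4, 5, 8–18, from but-2-yn-1-ol).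

**Steps most likely to fail**

Step 15 (macrocyclisation). Intermolecular coupling to oligomers, β-hydride elimination or protodeboronation of the alkyl partner, and ionisation of the C6 allylic acetate by zerovalent palladium may compete with ring closure. The fallback makes the same bond from the zinc side under base-free conditions. From 22, hydroboration with 9-BBN-H and oxidation with NaBO3·4H2O would give the primary alcohol F1. I2, PPh3 and imidazole would convert it into the primary iodide F2. Zinc dust with LiCl in THF should insert only into the sp3 C–I bond to give the alkylzinc iodide F3. Slow addition of F3 to Pd2(dba)3/SPhos in THF/NMP would close the ring by intramolecular Negishi coupling, rejoining the route at 24.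

Step 17 (epoxidation in the ring). The conformation of the ten-membered ring may override the tartrate and give poor facial selectivity, and the titanium Lewis acid may trigger transannular opening of the epoxide by the C4=C5 olefin. The fallback changes to nucleophilic epoxidation. From 25, MnO2 would give the ring enal F4. Aqueous H2O2 with a 9-amino-9-deoxy-epi-cinchona primary amine salt (iminium-catalysed Weitz–Scheffer-type epoxidation; the quinine- or quinidine-derived catalyst is chosen for the (1R,10S) face) would then give the epoxy aldehyde directly, rejoining the route at 27.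

Step 8 (ketone formation). Wurtz homocoupling during formation of the allylic Grignard reagent, retro-aldol cleavage of the magnesium aldolate, and migration of the 1,1-disubstituted olefin into conjugation with the new ketone may erode the step. The fallback sets C8 by reagent-controlled allylation of an aldehyde instead of ketone formation and reduction. From 10, Et3SiCl and imidazole would give the silyl ether F5, and i-Bu2AlH at −78 °C the aldehyde F6. Separately, 13 and Bu3SnLi would give the allylstannane F7. Keck allylation of F6 with F7 under (R)-BINOL/Ti(OiPr)4, chosen to add to the aldehyde face that gives the (8R) carbinol, would give the homoallylic alcohol F8. PPTS in MeOH would remove the triethylsilyl group and rejoin the route at 17.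

**Further compounds**

F1 | step 15 | (3E,6R,7S,8R,9Z)-4-{[(tert-butyldimethylsilyl)oxy]methyl}-1-hydroxy-10-iodo-7-(propan-2-yl)undeca-3,9-diene-6,8-diyl diacetate | CC(=O)O[C@H]([C@@H](C(C)C)[C@H](OC(C)=O)C/C(CO[Si](C)(C)C(C)(C)C)=C\CCO)/C=C(/C)I
F2 | step 15 | (3E,6R,7S,8R,9Z)-4-{[(tert-butyldimethylsilyl)oxy]methyl}-1,10-diiodo-7-(propan-2-yl)undeca-3,9-diene-6,8-diyl diacetate | CC(=O)O[C@H]([C@@H](C(C)C)[C@H](OC(C)=O)C/C(CO[Si](C)(C)C(C)(C)C)=C\CCI)/C=C(/C)I
F3 | step 15 | alkylzinc iodide from F2 (zinc on C1 of the undecadiene chain) | CC(=O)O[C@H]([C@@H](C(C)C)[C@H](OC(C)=O)C/C(CO[Si](C)(C)C(C)(C)C)=C\CC[Zn]I)/C=C(/C)I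
F4 | step 17 | (1S,2Z,6E,9R,10S)-7-formyl-3-methyl-10-(propan-2-yl)cyclodeca-2,6-diene-1,9-diyl diacetate | CC(=O)O[C@H]1/C=C(/C)CC/C=C(/C=O)C[C@@H](OC(C)=O)[C@@H]1C(C)C
F5 | step 8 | (2R,3R,4Z)-5-iodo-N-methoxy-N-methyl-2-(propan-2-yl)-3-[(triethylsilyl)oxy]hex-4-enamide | CC[Si](CC)(CC)O[C@H]([C@@H](C(C)C)C(=O)N(C)OC)/C=C(/C)I
F6 | step 8 | (2R,3R,4Z)-5-iodo-2-(propan-2-yl)-3-[(triethylsilyl)oxy]hex-4-enal | CC[Si](CC)(CC)O[C@H]([C@@H](C(C)C)C=O)/C=C(/C)I
F7 | step 8 | tert-butyldimethyl({2-[(tributylstannyl)methyl]prop-2-en-1-yl}oxy)silane | C=C(C[Sn](CCCC)(CCCC)CCCC)CO[Si](C)(C)C(C)(C)C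
F8 | step 8 | (4R,5S,6R,7Z)-1-[(tert-butyldimethylsilyl)oxy]-8-iodo-2-methylidene-5-(propan-2-yl)-6-[(triethylsilyl)oxy]non-7-en-4-ol | CC[Si](CC)(CC)O[C@H]([C@@H](C(C)C)[C@H](O)CC(=C)CO[Si](C)(C)C(C)(C)C)/C=C(/C)I
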